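## Retrosynthetic overview

1. The target is a linear chain of four benzene rings, A–B–C–D, joined by three ether oxygens. It has ten free hydroxyls and no stereocentre. No ring has to be built: the four rings are bought and joined in the order A, B, C, D.
2. Structural feature used: each bridging oxygen sits on a carbon whose two ring neighbours both carry oxygen (C1 of ring A, C4 of ring B, C4 of ring C). Its other bond goes to C1 of the next ring (B, C, D), which is para to that ring's own doubly flanked C4–O. This repeat is what oxygen-to-para-carbon coupling of 2,6-dioxygenated phenoxyl radicals produces.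
3. Last disconnection: nine of the ten hydroxyls come from eight methyl ethers (BBr3) and one benzyl ether. The benzyl ether is removed first by hydrogenolysis, so that no benzyl cation meets the electron-rich rings.
4. Key disconnection: the bonds O–C1(B), O–C1(C) and O–C1(D) are cut together. This leads back to one para-blocked chain starter, 4-benzyloxy-2,6-dimethoxyphenol (ring A), and three molecules of 2,6-dimethoxyphenol (rings B, C, D), joined in one copper–pyridine–O2 oxidation.
5. The chain starter comes from 2,6-dimethoxy-1,4-benzoquinone by reduction and benzylation of the unflanked hydroxyl.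

Key step: step 3

Remark: the target has no stereogenic element (the diaryl ether axes rotate freely), so no configuration has to be set. 2,6-Dimethoxy-1,4-benzoquinone, benzyl bromide and 2,6-dimethoxyphenol are taken as commercial.

## Route

Step 1
Reactants: 1 2,6-dimethoxy-1,4-benzoquinone
Product: 2 2,6-dimethoxybenzene-1,4-diol
Conditions: Na2S2O4, H2O/EtOAc, rt, Ar
Reagents that add atoms: none
Why: Dithionite reduction of a 1,4-benzoquinone to its hydroquinone is a fast two-electron, two-proton transfer that leaves both methoxy groups untouched.

Step 2
Reactants: 2 2,6-dimethoxybenzene-1,4-diol; 3 benzyl bromide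
Product: 4 4-(benzyloxy)-2,6-dimethoxyphenol
Conditions: BnBr (1.0 equiv), K2CO3 (1.0 equiv), degassed DMF, Ar, 0 °C to rt
Reagents that add atoms: benzyl bromide (3), BrCc1ccccc1
Why: This is a Williamson ether synthesis in which the C4 hydroxyl, flanked only by ring hydrogens and acidified by two meta methoxy groups, should be alkylated before the C1 hydroxyl, which is crowded and hydrogen-bonded by its two ortho methoxy groups.

Step 3
Reactants: 4 4-(benzyloxy)-2,6-dimethoxyphenol (1 equiv); 5 2,6-dimethoxyphenol (syringol, 3 equiv)
Product: 8 4-{4-[4-(4-benzyloxy-2,6-dimethoxyphenoxy)-2,6-dimethoxyphenoxy]-2,6-dimethoxyphenoxy}-2,6-dimethoxyphenol (capped tetramer phenol), via capped dimer phenol 6 (not isolated), via capped trimer phenol 7 (not isolated)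
Conditions: CuCl (20 mol %), pyridine (40 equiv), O2 (1 atm), 4 Å MS, toluene, 25 °C; 5 (3.0 equiv) by syringe pump over 12 h, HPLC control; aq. Na2EDTA quench; chromatography, then preparative HPLC
Reagents that add atoms: 2,6-dimethoxyphenol (5), COc1cccc(OC)c1O
Why: Proposed new method: CuCl/pyridine/O2 oxidises 4, the most easily oxidised phenol in the flask, to a phenoxyl radical that has no productive self-coupling (its C4 carries the benzyloxy group, and any oxygen-to-C4 adduct is a quinone ketal that dissociates again), so it persists, while slowly fed 5 gives a short-lived phenoxyl with high spin density on its free C4. The oxygen of the persistent radical bonds to that C4, the 4-aryloxycyclohexa-2,5-dienone so formed tautomerises to the 4-aryloxyphenol 6, and 6 and then 7, which are again para-blocked and easier to oxidise than 5, run through the same cycle to 8, O2 ending as water. The closest known reaction type is the copper–amine oxidative coupling polymerisation of 2,6-disubstituted phenols to poly(1,4-phenylene oxide)s, in which para-substituted phenols such as 2,4,6-trimethylphenol are known to be built in as the non-phenolic chain end; not yet shown are the use of 5 as the chain-extending unit on a 4-alkoxy starter and the arrest at one defined tetramer. No ring is closed and no stereocentre is made. The step needs C–O rather than para C–C bonding, which 5 on its own tends to prefer (giving the tetramethoxydiphenoquinone): C–C pairing takes two radicals of 5 and the wanted coupling only one, so a low stationary concentration of 5 against an excess of para-blocked radicals, backed by a large pyridine-to-copper ratio and room temperature, should tip the balance, and the blocked para carbons of 4, 6 and 7 fix the direction of growth because only their oxygen can bond irreversibly. Chain length is not fixed by the substrate but by the three-to-one feed, by initiation at 4 being faster than propagation, by quenching as soon as HPLC shows 8 at its maximum, and by separating 8 from homologues that differ by one C8H8O3 unit each.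

Step 4
Reactants: 8 capped tetramer phenol
Product: 9 4-{4-[4-(4-hydroxy-2,6-dimethoxyphenoxy)-2,6-dimethoxyphenoxy]-2,6-dimethoxyphenoxy}-2,6-dimethoxyphenol (tetramer diphenol, octamethyl ether)
Conditions: H2 (1 atm), Pd/C, EtOAc/MeOH, rt
Reagents that add atoms: none
Why: Catalytic hydrogenolysis cleaves only the benzylic C–O bond and leaves diaryl and methyl ethers alone, and removing the benzyl group here avoids Friedel–Crafts benzylation of the electron-rich rings in the Lewis acid step that follows.

Step 5
Reactants: 9 tetramer diphenol, octamethyl ether
Product: 10 5-{4-[4-(2,4,6-trihydroxyphenoxy)-2,6-dihydroxyphenoxy]-2,6-dihydroxyphenoxy}benzene-1,2,3-triol (target)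
Conditions: BBr3 (20 equiv), CH2Cl2, −78 °C to rt, Ar; degassed H2O, 0 °C; Sephadex LH-20 or reversed-phase HPLC with degassed acidified eluents
Reagents that add atoms: none
Why: In this Lewis acid ether cleavage boron binds each methoxy oxygen and bromide attacks the methyl carbon by SN2, whereas the three diaryl ether oxygens offer no sp3 carbon and should survive, as is known for BBr3 demethylation of poly(2,6-dimethoxy-1,4-phenylene oxide).

## Compound list

1 | 2,6-dimethoxy-1,4-benzoquinone | COC1=CC(=O)C=C(OC)C1=O | starting material
2 | 2,6-dimethoxybenzene-1,4-diol | COc1cc(O)cc(OC)c1O | intermediate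
3 | benzyl bromide | BrCc1ccccc1 | starting material
4 | 4-(benzyloxy)-2,6-dimethoxyphenol (chain starter, ring A) | COc1cc(OCc2ccccc2)cc(OC)c1O | intermediate
5 | 2,6-dimethoxyphenol (syringol; rings B, C, D) | COc1cccc(OC)c1O | starting material
6 | 4-(4-benzyloxy-2,6-dimethoxyphenoxy)-2,6-dimethoxyphenol (capped dimer phenol) | COc1cc(OCc2ccccc2)cc(OC)c1Oc1cc(OC)c(O)c(OC)c1 | intermediate
7 | 4-[4-(4-benzyloxy-2,6-dimethoxyphenoxy)-2,6-dimethoxyphenoxy]-2,6-dimethoxyphenol (capped trimer phenol) | COc1cc(OCc2ccccc2)cc(OC)c1Oc1cc(OC)c(Oc2cc(OC)c(O)c(OC)c2)c(OC)c1 | intermediate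
8 | 4-{4-[4-(4-benzyloxy-2,6-dimethoxyphenoxy)-2,6-dimethoxyphenoxy]-2,6-dimethoxyphenoxy}-2,6-dimethoxyphenol (capped tetramer phenol) | COc1cc(OCc2ccccc2)cc(OC)c1Oc1cc(OC)c(Oc2cc(OC)c(Oc3cc(OC)c(O)c(OC)c3)c(OC)c2)c(OC)c1 | intermediate
9 | 4-{4-[4-(4-hydroxy-2,6-dimethoxyphenoxy)-2,6-dimethoxyphenoxy]-2,6-dimethoxyphenoxy}-2,6-dimethoxyphenol | COc1cc(O)cc(OC)c1Oc1cc(OC)c(Oc2cc(OC)c(Oc3cc(OC)c(O)c(OC)c3)c(OC)c2)c(OC)c1 | intermediate
10 | 5-{4-[4-(2,4,6-trihydroxyphenoxy)-2,6-dihydroxyphenoxy]-2,6-dihydroxyphenoxy}benzene-1,2,3-triol | Oc1cc(O)c(Oc2cc(O)c(Oc3cc(O)c(Oc4cc(O)c(O)c(O)c4)c(O)c3)c(O)c2)c(O)c1 | target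

## Step count

Total step count: 5. Longest linear sequence: 5 steps (1, 2, 4, 8, 9, 10).

## Steps most likely to fail

**1. Step 3.**
- Two monomer radicals may pair through their para carbons and be oxidised further.
- The monomer may start chains through its own oxygen, giving chains that lack the para oxygen of ring A.
- End units may move between chains through quinone ketals and broaden the chain-length distribution once the feed ends.
- If water builds up, the starter may lose its benzyl group oxidatively.
- The homologues may be hard to separate. Material that stops short of four rings is still a competent chain starter and can be returned to the same conditions.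

Fallback, from 4 and 5 back to 8, using iterative Ullmann diaryl ether synthesis. Monomer 5 is brominated para to the hydroxyl (NBS, CHCl3, low temperature) to 4-bromo-2,6-dimethoxyphenol F1. The hydroxyl is then masked (NaH, MOMCl, THF) to give 5-bromo-1,3-dimethoxy-2-(methoxymethoxy)benzene F2. Copper-catalysed coupling (CuI, picolinic acid, K3PO4, DMSO, 90 °C) is known to accept di-ortho-substituted phenols and electron-rich aryl bromides. It joins 4 and F2 to the capped dimer MOM ether F3, and HCl in MeOH frees 6. The same two operations on 6 give the capped trimer MOM ether F4 and then 7. On 7 they give the capped tetramer MOM ether F5 and then 8, with chain length fixed by the number of cycles.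

**2. Step 5.**
- Partly cleaved aryloxyboron species may precipitate and stop the cleavage before all eight methyl groups are gone.
- The pyrogallol-type ring D and the other electron-rich rings may be oxidised by air during aqueous work-up and chromatography.

Fallback, from 9 back to 10, by derivatising, purifying and then releasing the phenol. After the BBr3 treatment and quench the crude polyphenol is not purified. It is peracetylated (Ac2O, pyridine, DMAP) to the air-stable deca-acetate of the target F6. This is purified on silica or by crystallisation, where under-cleaved material that still carries methoxy groups separates and can be resubmitted. Acid-catalysed transesterification (HCl from AcCl in degassed MeOH, rt, Ar) then releases 10 beside a volatile ester only. The free polyphenol therefore meets neither base nor chromatography.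

**3. Step 2.**
- Alkylation may occur at the flanked hydroxyl or at both hydroxyls.
- The hydroquinone may be reoxidised by air under base.

Fallback, from 2 back to 4, differentiating the two oxygens by acyl transfer on air-stable esters. Acetylation of 2 (Ac2O, pyridine) gives 2,6-dimethoxybenzene-1,4-diyl diacetate F7. One equivalent of pyrrolidine (THF, 0 °C) should remove only the unhindered ester, which also has the better leaving phenoxide, giving 4-hydroxy-2,6-dimethoxyphenyl acetate F8. Benzylation with 3 (K2CO3, acetone) gives 4-(benzyloxy)-2,6-dimethoxyphenyl acetate F9. Methanolysis (K2CO3, MeOH, Ar) then returns 4.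

## Further compounds

F1 | step 3 | 4-bromo-2,6-dimethoxyphenol | COc1cc(Br)cc(OC)c1O
F2 | step 3 | 5-bromo-1,3-dimethoxy-2-(methoxymethoxy)benzene | COCOc1c(OC)cc(Br)cc1OC
F3 | step 3 | capped dimer MOM ether (methoxymethyl ether of 6) | COc1cc(OCc2ccccc2)cc(OC)c1Oc1cc(OC)c(OCOC)c(OC)c1
F4 | step 3 | capped trimer MOM ether (methoxymethyl ether of 7) | COc1cc(OCc2ccccc2)cc(OC)c1Oc1cc(OC)c(Oc2cc(OC)c(OCOC)c(OC)c2)c(OC)c1
F5 | step 3 | capped tetramer MOM ether (methoxymethyl ether of 8) | COc1cc(OCc2ccccc2)cc(OC)c1Oc1cc(OC)c(Oc2cc(OC)c(Oc3cc(OC)c(OCOC)c(OC)c3)c(OC)c2)c(OC)c1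
F6 | step 5 | deca-acetate of the target | CC(=O)Oc1cc(OC(C)=O)c(Oc2cc(OC(C)=O)c(Oc3cc(OC(C)=O)c(Oc4cc(OC(C)=O)c(OC(C)=O)c(OC(C)=O)c4)c(OC(C)=O)c3)c(OC(C)=O)c2)c(OC(C)=O)c1
F7 | step 2 | 2,6-dimethoxybenzene-1,4-diyl diacetate | COc1cc(OC(C)=O)cc(OC)c1OC(C)=O
F8 | step 2 | 4-hydroxy-2,6-dimethoxyphenyl acetate | COc1cc(O)cc(OC)c1OC(C)=O
F9 | step 2 | 4-(benzyloxy)-2,6-dimethoxyphenyl acetate | COc1cc(OCc2ccccc2)cc(OC)c1OC(C)=O
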